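**Plan**

1. Retrosynthesis (quinone numbering: C1=O, C2–OH, C3–docosyl, C4=O, C5–OMe, C6–H): the O–CH3 bond at C5 is cut first, then the ring bonds C1–C6 and C3–C4 together. This leaves a 2-oxopentacosanoyl unit (C1–C2–C3 plus chain) and a pyruvoyl unit (C4–C5–C6).
2. Enabling feature: the 2,5-dioxygenated 1,4-benzoquinone ring is the enol tautomer of cyclohexane-1,2,4,5-tetraone, the head-to-tail cyclic dimer of two 2-oxo acyl units. Each unit has a nucleophilic C3 and an acyl C1, the pattern by which fungi assemble terphenylquinone cores from two 2-oxo acids.
3. Forward, chain: docosyl Grignard plus a C3 epoxy ester gives the 2-hydroxy acid, then its acetonide, then a 5-alkylidene-1,3-dioxolan-4-one. This is the masked enol of the 2-oxo acid and can only donate its acyl group.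
4. Forward, ring: a pyruvate enolate is acylated by the dioxolanone, acetone is lost, and the released enolate closes the only ring by Dieckmann condensation, directly at the quinone oxidation level. The unhindered C5–OH is then methylated.
5. Stereochemistry: the target has no stereocentre. The racemic carbinol of step 1 and the alkene geometry of step 3 are both erased.

Key step: step 4

Remark: the side chain is read as unbranched docosyl (C22). Racemic methyl glycidate is used because its stereocentre becomes sp2 in step 3.

**Step 1**
Reactants: 1 1-bromodocosane; 2 methyl oxirane-2-carboxylate (methyl glycidate, racemic)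
Product: 5 2-hydroxypentacosanoic acid (racemic), via docosylmagnesium bromide 3 (not isolated), via methyl 2-hydroxypentacosanoate 4 (not isolated)
Conditions: Mg, THF, 50 °C; then CuI (10 mol%), 2, THF, −40 → 0 °C; then LiOH, MeOH/H2O, 50 °C; aq. HCl
Reagents that add atoms: lithium hydroxide (aqueous), [Li+].[OH-]
Why: Copper-catalysed Grignard opening of the epoxide at its unsubstituted terminus (SN2) should outrun addition to the ester at low temperature, and saponification in the same flask gives the acid; the new carbinol centre is racemic and is removed in step 3.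

**Step 2**
Reactants: 5 2-hydroxypentacosanoic acid
Product: 6 2,2-dimethyl-5-tricosyl-1,3-dioxolan-4-one (racemic)
Conditions: Me2C(OMe)2, p-TsOH (cat.), acetone, rt
Reagents that add atoms: 2,2-dimethoxypropane, COC(C)(C)OC
Why: Acid-catalysed transketalisation of an alpha-hydroxy acid with 2,2-dimethoxypropane is the standard entry to 2,2-dimethyl-1,3-dioxolan-4-ones and is driven by loss of methanol.

**Step 3**
Reactants: 6 2,2-dimethyl-5-tricosyl-1,3-dioxolan-4-one
Product: 8 (5Z)-2,2-dimethyl-5-tricosylidene-1,3-dioxolan-4-one, via 5-bromo-2,2-dimethyl-5-tricosyl-1,3-dioxolan-4-one 7 (not isolated)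
Conditions: NBS, AIBN (cat.), PhCF3, 85 °C; then Et3N, 0 °C → rt
Reagents that add atoms: none
Why: Wohl–Ziegler bromination should select the single captodative tertiary C5–H (between ring oxygen and lactone carbonyl) over the secondary chain hydrogens, and E2 loss of HBr can only give the exocyclic alkene, drawn as the expected Z isomer although either isomer serves.

**Step 4**
Reactants: 8 (5Z)-2,2-dimethyl-5-tricosylidene-1,3-dioxolan-4-one; 9 methyl 2-(trimethylsilyloxy)prop-2-enoate
Product: 12 3-docosyl-2,5-dihydroxycyclohexa-2,5-diene-1,4-dione, via potassium enolate of methyl pyruvate 10 (not isolated), via potassium enolate of methyl 2,4,5-trioxooctacosanoate 11 (not isolated)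
Conditions: 9, KOtBu, THF, −78 °C; then 8, −78 → 0 °C; then NaOMe, MeOH, 0 °C → rt; aq. HCl
Reagents that add atoms: none
Why: Proposed new method: KOtBu desilylates 9 to the pyruvate enolate 10, whose CH2 carbon attacks the lactone carbonyl of 8 (quinone bond C6–C1); the tetrahedral adduct collapses with loss of acetone and so releases the enolate of the long-chain 2-oxo unit (11), whose carbon (future C3) then attacks the pyruvate ester carbonyl under NaOMe (bond C3–C4), methoxide leaves, and the doubly deprotonated hydroxyquinone results as the thermodynamic sink. The closest known reaction types are the acylation of ester enolates by 5-ylidene-1,3-dioxolan-4-ones with release of a latent enolate, and the base-mediated head-to-tail self-condensation of 2-oxo esters to 3,6-disubstituted 2,5-dihydroxy-1,4-benzoquinones. The carbocycle closes by a 6-(enolendo)-exo-trig Dieckmann condensation, and an enol lactone from competing O-acylation should be reopened by methoxide and led to the same anion. No stereocentre is formed. The step needs cross-selectivity between two 2-oxo acyl units and must avoid their aldol–lactonisation: 8 has neither a ketone carbonyl nor an enolisable alpha-hydrogen and can only donate its acyl group, 10 is made from a silyl enol ether so that no free pyruvate ketone is present, and the nucleophilic carbon of the long-chain unit is unmasked only by the first bond formation itself.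

**Step 5**
Reactants: 12 3-docosyl-2,5-dihydroxycyclohexa-2,5-diene-1,4-dione
Product: 13 3-docosyl-2-hydroxy-5-methoxycyclohexa-2,5-diene-1,4-dione (target)
Conditions: MeOH/CHCl3, H2SO4 (cat.), 50 °C, stopped at the monoether
Reagents that add atoms: methanol, CO
Why: Vinylogous Fischer esterification (acid-catalysed addition–elimination of methanol at a hydroxyquinone carbon) should occur at C5, which is flanked by C6–H, and not at C2, whose hydroxyl is shielded by the docosyl group and whose ether would be twisted out of conjugation.

**Compound list**

1 | 1-bromodocosane | CCCCCCCCCCCCCCCCCCCCCCBr | starting material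
2 | methyl oxirane-2-carboxylate (racemic) | COC(=O)C1CO1 | starting material
3 | docosylmagnesium bromide | CCCCCCCCCCCCCCCCCCCCCC[Mg]Br | intermediate
4 | methyl 2-hydroxypentacosanoate (racemic) | CCCCCCCCCCCCCCCCCCCCCCCC(O)C(=O)OC | intermediate
5 | 2-hydroxypentacosanoic acid (racemic) | CCCCCCCCCCCCCCCCCCCCCCCC(O)C(=O)O | intermediate
6 | 2,2-dimethyl-5-tricosyl-1,3-dioxolan-4-one (racemic) | CCCCCCCCCCCCCCCCCCCCCCCC1OC(C)(C)OC1=O | intermediate
7 | 5-bromo-2,2-dimethyl-5-tricosyl-1,3-dioxolan-4-one (racemic) | CCCCCCCCCCCCCCCCCCCCCCCC1(Br)OC(C)(C)OC1=O | intermediate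
8 | (5Z)-2,2-dimethyl-5-tricosylidene-1,3-dioxolan-4-one | CCCCCCCCCCCCCCCCCCCCCC/C=C1\OC(C)(C)OC1=O | intermediate
9 | methyl 2-(trimethylsilyloxy)prop-2-enoate | C=C(O[Si](C)(C)C)C(=O)OC | starting material
10 | potassium enolate of methyl pyruvate (potassium 3-methoxy-3-oxoprop-1-en-2-olate) | C=C([O-])C(=O)OC.[K+] | intermediate
11 | potassium enolate of methyl 2,4,5-trioxooctacosanoate (5Z enolate, first-formed tautomer) | CCCCCCCCCCCCCCCCCCCCCC/C=C(\[O-])C(=O)CC(=O)C(=O)OC.[K+] | intermediate
12 | 3-docosyl-2,5-dihydroxycyclohexa-2,5-diene-1,4-dione | CCCCCCCCCCCCCCCCCCCCCCC1=C(O)C(=O)C=C(O)C1=O | intermediate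
13 | 3-docosyl-2-hydroxy-5-methoxycyclohexa-2,5-diene-1,4-dione | CCCCCCCCCCCCCCCCCCCCCCC1=C(O)C(=O)C=C(OC)C1=O | target

**Summary**

Total step count: 5. Longest linear sequence: 5 steps (1 → 5 → 6 → 8 → 12 → 13).

**Steps most likely to fail**

Step 4 (proposed new method). The pyruvate enolate may condense with itself before it acylates, may add in conjugate fashion to the alkylidene carbon instead of substituting at the lactone carbonyl, or the two 2-oxo units may be set free and drift into aldol–lactonisation. The fallback gives up ring construction and functionalises a preformed arene by known chemistry. It sets out from 1 and comes back at 12. Commercial 1,2,4,5-tetramethoxybenzene is lithiated between two methoxy groups (n-BuLi, TMEDA, THF, 0 °C) and alkylated with 1 to give 3-docosyl-1,2,4,5-tetramethoxybenzene F1. BBr3 in CH2Cl2 (−78 °C → rt) should cleave all four methyl ethers to 3-docosylbenzene-1,2,4,5-tetrol F2, which is oxidised by air during aqueous work-up to 12.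

Step 5. Methylation may run on to the diether, or the selectivity between the two hydroxyls may be incomplete. The fallback replaces selective ether formation by selective ether cleavage. It sets out from 12 and comes back at 13. Both hydroxyls are methylated (Me3SiCHN2, MeOH/toluene, rt) to 3-docosyl-2,5-dimethoxycyclohexa-2,5-diene-1,4-dione F3. Aqueous HClO4 in dioxane should then hydrolyse only the C2 methoxy group, which the neighbouring docosyl chain twists out of conjugation and makes the more labile vinylogous ester, to give 13.

Step 3. Hydrogen abstraction along the 22 methylene groups, over-bromination, or opening of the bromo lactone may compete with the wanted C5 bromination. The fallback replaces the radical step by enolate chemistry. It sets out from 6 and comes back at 8. The lactone enolate (LiN(iPr)2, THF, −78 °C) is trapped with PhSeBr to give 2,2-dimethyl-5-(phenylselanyl)-5-tricosyl-1,3-dioxolan-4-one F4. Oxidation with H2O2 (CH2Cl2, 0 °C) and syn-elimination of the selenoxide, which can only remove a chain hydrogen, gives 8.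

**Further compounds**

F1 | step 4 | 3-docosyl-1,2,4,5-tetramethoxybenzene | CCCCCCCCCCCCCCCCCCCCCCc1c(OC)c(OC)cc(OC)c1OC
F2 | step 4 | 3-docosylbenzene-1,2,4,5-tetrol | CCCCCCCCCCCCCCCCCCCCCCc1c(O)c(O)cc(O)c1O
F3 | step 5 | 3-docosyl-2,5-dimethoxycyclohexa-2,5-diene-1,4-dione | CCCCCCCCCCCCCCCCCCCCCCC1=C(OC)C(=O)C=C(OC)C1=O
F4 | step 3 | 2,2-dimethyl-5-(phenylselanyl)-5-tricosyl-1,3-dioxolan-4-one | CCCCCCCCCCCCCCCCCCCCCCCC1([Se]c2ccccc2)OC(C)(C)OC1=O
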